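# Proposed synthesis of CNP0172137.1 (compound 22) by aryne insertion into a carboxylic acid

Atom numbers (O1, C2, C3, C4, C4a, C5–C8, C8a) refer to the chromanone skeleton of the target. Coumarin numbering is used only for compounds 1–6 and is flagged where it matters.

## The problem

Compound 22 is a chroman-4-one whose benzene ring (ring A) is substituted at all six carbons. C8a carries the ring oxygen O1, C4a the C4 carbonyl, C5 a free phenol, C6 a prenyl group, C7 a methyl ether, and C8 a 1-phenyl-2-carboxyethyl chain. Three stereocentres are needed: C2 (S) and C3 (R) with cis methyl groups in the pyranone ring (ring B), and the benzylic carbon on C8 (R). The benzylic centre is separated from C2 and C3 by O1 and the arene, so it cannot direct them and must be set on its own. The ring pair is a 1,2-relationship that a single syn addition can set together. The cis arrangement is the fragile one: C3 is alpha to the ketone and drifts to trans through the enol, and base can open ring B by retro-oxa-Michael reaction. The prenyl group cyclises onto the neighbouring phenol under acid and does not survive hydrogenation, and the acid must be masked whenever a carboxylate is the reagent. The feature that opens the route is that the C8a–O1 and C4a–C4 bonds sit on adjacent carbons of ring A. An aryne with its triple bond between C4a and C8a can take both the oxygen and the acyl carbon from one carboxylic acid, and the C5 oxygen beside C4a is placed to steer that addition.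

## Retrosynthesis

**Acid (22 from 21).** Only the ester C–O bond is cut. The acid is carried as its methyl ester from the lactone opening onward. A free acid would compete with acid 13 for the aryne, and the methoxide released in the key step exchanges degenerately with a methyl ester. The forward step must cleave the ester without a base strong enough to epimerise C3.

**Prenyl group (21 from 20 from 19).** The C6–CH2 bond is cut by a Claisen transform back to the tertiary allyl ether 20, and then the O–C bond back to phenol 19. Direct C-prenylation would need acid or a phenoxide and would not be regioselective. Carrying the olefin through the hydrogenation is excluded. C6 is the only free ortho position of the C5 oxygen, so the rearrangement has one outcome. It must be run neutral so that the cis ring survives.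

**Ring stereocentres (19 from 18 from 17 from 16).** The C2–H and C3–H bonds are cut, leading to the flat chromone 16. A syn hydrogenation gives the cis pair in one event, and 16 has no ring stereocentre to lose under the heat and base of the step that makes it. The forward reaction needs catalyst-controlled facial selectivity on a tetrasubstituted C2=C3 bond. Over-reduction to chromanol 17 is accepted and undone by oxidation to 18, and the benzyl ether is then removed under neutral conditions.

**Key disconnection (16 from 10 and 13).** The C8a–O1, C4a–C4 and O1–C2 bonds are cut. Acylation of a phenol at C4a followed by oxa-Michael closure would require the C8a phenol to be distinguished from the C5 and C7 oxygens. It would also give ring B without control. Here O1 arrives with the acid, so no phenol differentiation is needed. Precursor 10 holds only the benzylic centre and 13 is an achiral five-carbon acid. The forward step must add the carboxylate at C8a, transfer the acyl group faster than the aryl anion is protonated, and close the ring by addition–elimination.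

**Aryne precursor (10 from 7 from 6 from 5).** The C4a–Si and O–S bonds are cut, back to the ortho-bromophenol 7 (retro-Brook route). The phenol of 7 is the lactone oxygen of dihydrocoumarin 6. The bromine is placed at the lactone stage (5 to 6), where coumarin C8, the future C4a, is the favoured site. In the free phenol the para position would compete. The forward steps need regioselective bromination and a halogen–lithium exchange that tolerates the ester.

**Benzylic centre (5 from 3 and 4).** The C4–phenyl bond (coumarin numbering) is cut. The coumarin ties the future O1 to the side-chain carboxyl, so the 3,3-diarylpropanoate arises with its oxygen pattern fixed: coumarin O1 becomes O1, C7–O becomes C5–O, and C5–O becomes C7–OMe. The forward step is an asymmetric 1,4-addition of 4 to a peri-substituted, electron-rich coumarin.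

**Oxygen pattern (3 from 2 from 1).** Two O–C bonds are cut. The more acidic 7-hydroxyl of 1 is benzylated first and the other is methylated. Benzyl is chosen for the future C5 oxygen because it polarises the aryne, survives fluoride and homogeneous hydrogenation, and leaves by neutral hydrogenolysis.

**Acid partner (13 from 12 from 11).** The enol ether C–O bond is cut back to keto ester 11. The methoxy group is the leaving group of the ring closure.

## Roads not taken

**Alternative 1:** The cut is through ring A itself (C7–C8, C4a–C8a and C6–C7), leading to cyclobutenone A1 and the chiral siloxyalkyne A2. Heating opens A1 to a vinylketene, which adds A2 in a [2+2] sense. A second ring opening and 6π closure give phenol A3 (Danheiser benzannulation).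
- Merits: the crowded arene is made in one convergent step with intrinsic regiochemistry, and the prenyl group is in place from the start. In both respects it is better than the chosen plan, which must trust aryne polarisation and spend two steps on prenylation.
- Weak points: A3 has no pyranone ring. C4a is still a C–H, so acylation and ring closure remain, and with them the whole cis-C2/C3 problem. Three differently protected oxygens must be sorted, including cleavage of an ethyl ether beside a methyl ether and a prenyl group. The side chain is at the alcohol level and needs later oxidation.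
- Comparison: the chosen plan delivers O1, C4 and the closed ring in one step and reduces the ring stereochemistry to one facial choice.

**Alternative 2:** The cut is C2–C3, leading to diazoketone A4. Rh2(S-PTTL)4 (dirhodium tetrakis(N-phthaloyl-tert-leucinate)) would generate the carbenoid, which inserts into an O–CH2 hydrogen of the C8a ethoxy group to give A5.
- Merits: every substituent is in place, both ring stereocentres are set in one catalytic step, and only two deprotections follow. If it worked it would be shorter after the key step than the chosen plan.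
- Weak points: a diazoketone with an alpha-methyl group is prone to 1,2-hydride shift to the enone. The ether oxygen can form an oxonium ylide that rearranges to a benzofuranone. The prenyl olefin invites cyclopropanation. Six-membered insertion with cis and enantiocontrol is not established for this substrate type.
- Comparison: the chosen plan also rests on an unproven asymmetric step, but that step has only one stereochemical variable (the face) and a known fallback. The carbenoid has several competing channels.

**Alternative 3:** The cut is C4–C4a, leading to the iodoaryl ether A6, whose C2 and C3 centres come from a chiral-pool hydroxy acid. Iodine–lithium exchange with t-BuLi and attack on the tethered Weinreb amide would give A7.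
- Merits: the ring configuration is secure and no asymmetric catalysis or aryne regiochemistry is involved. In stereochemical certainty it is better than the chosen plan.
- Weak points: A6 requires etherification of a doubly ortho-substituted phenol at a secondary carbon beta to a carbonyl, where elimination to the unsaturated amide competes, and the aryloxide is a good E1cB leaving group. t-BuLi must spare a methyl ester. The MOM group in A7 has to be removed with acid beside a prenyl phenol and an epimerisable C3.
- Comparison: the chosen plan forms O1–C2 by an irreversible addition–elimination on a flat chromone and uses organolithium only early, before any ring stereocentre exists.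

Key step: step 9

Assumption: the ligand enantiomer named in step 3 is that expected by analogy with the parent coumarin series. If the first run shows the opposite sense, the mirror-image ligand is used and nothing else changes. The ligand enantiomer that gives 17, as established by a first run, is used in step 10.

## Route

Step 1
Reactants: 1 5,7-dihydroxy-2H-chromen-2-one
Product: 2 7-(benzyloxy)-5-hydroxy-2H-chromen-2-one
Conditions: BnBr (1 equiv), K2CO3 (1 equiv), DMF, 0 °C to rt
Reagents that add atoms: benzyl bromide, BrCc1ccccc1
Why: Williamson etherification; the 7-hydroxyl is para to C4a and conjugated through it with the lactone carbonyl, so it is the more acidic and less hindered phenol and should react first with one equivalent of base; bis-ether and regioisomer are removed by crystallisation.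

Step 2
Reactants: 2 7-(benzyloxy)-5-hydroxy-2H-chromen-2-one
Product: 3 7-(benzyloxy)-5-methoxy-2H-chromen-2-one
Conditions: MeI, K2CO3, acetone, 56 °C
Reagents that add atoms: iodomethane, CI
Why: Williamson methylation of the remaining phenol; the coumarin lactone tolerates carbonate in acetone.

Step 3
Reactants: 3 7-(benzyloxy)-5-methoxy-2H-chromen-2-one; 4 phenylboronic acid (excess)
Product: 5 (R)-7-(benzyloxy)-5-methoxy-4-phenylchroman-2-one
Conditions: Rh(acac)(C2H4)2 (cat.), (R)-SEGPHOS, dioxane/H2O, 60 °C
Reagents that add atoms: none
Why: Hayashi–Miyaura asymmetric 1,4-addition of an arylboronic acid to a coumarin; the phenylrhodium–bisphosphine complex inserts the C3=C4 bond on the face chosen by the ligand and water releases the lactone, setting the benzylic centre as (R).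

Step 4
Reactants: 5 (R)-7-(benzyloxy)-5-methoxy-4-phenylchroman-2-one
Product: 6 (R)-7-(benzyloxy)-8-bromo-5-methoxy-4-phenylchroman-2-one
Conditions: NBS (1 equiv), MeCN, 0 °C, dark
Reagents that add atoms: N-bromosuccinimide, O=C1CCC(=O)N1Br
Why: Electrophilic aromatic bromination; C8 (coumarin numbering, the future C4a) is para to the C5 methoxy group and less hindered than C6, which lies between two alkoxy groups, as in C8 halogenation of 5,7-dialkoxychromones; the regiochemistry is to be confirmed by NMR correlation before going on.

Step 5
Reactants: 6 (R)-7-(benzyloxy)-8-bromo-5-methoxy-4-phenylchroman-2-one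
Product: 7 methyl (R)-3-[4-(benzyloxy)-3-bromo-2-hydroxy-6-methoxyphenyl]-3-phenylpropanoate
Conditions: NaOMe, MeOH/THF, 0 °C; then AcOH, 0 °C
Reagents that add atoms: sodium methoxide, [Na+].[O-]C
Why: Lactone methanolysis (transesterification) driven by formation of the phenoxide; a cold acetic acid quench gives the bromophenol ester, which is used at once to avoid relactonisation; the benzylic centre is not acidic.

Step 6
Reactants: 7 methyl (R)-3-[4-(benzyloxy)-3-bromo-2-hydroxy-6-methoxyphenyl]-3-phenylpropanoate
Product: 10 methyl (R)-3-[4-(benzyloxy)-6-methoxy-2-(trifluoromethylsulfonyloxy)-3-(trimethylsilyl)phenyl]-3-phenylpropanoate, via aryl trimethylsilyl ether 8 (not isolated), via lithium 2-silylphenoxide 9 (not isolated)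
Conditions: HMDS, THF, 60 °C, evaporate; n-BuLi, THF, −100 °C; Tf2O, −100 to −78 °C
Reagents that add atoms: hexamethyldisilazane, C[Si](C)(C)N[Si](C)(C)C; trifluoromethanesulfonic anhydride, O=S(=O)(OS(=O)(=O)C(F)(F)F)C(F)(F)F
Why: O-silylation, bromine–lithium exchange, anionic O-to-C silyl migration (retro-Brook rearrangement) and O-triflation, the standard route to ortho-silylaryl triflates; at −100 °C the exchange outruns addition to an aliphatic ester (as in Parham cyclisations), and the intramolecular silyl shift turns the aryllithium into a phenoxide that is inert to the ester.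

Step 7
Reactants: 11 methyl 2-methyl-3-oxobutanoate
Product: 12 methyl (E)-3-methoxy-2-methylbut-2-enoate
Conditions: HC(OMe)3, H2SO4 (cat.), MeOH, rt; distil
Reagents that add atoms: trimethyl orthoformate, COC(OC)OC
Why: Acid-catalysed ketalisation by the orthoformate and loss of methanol to the conjugated enol ether; the (E) isomer is the stable one, and the geometry is erased in the key step in any case.

Step 8
Reactants: 12 methyl (E)-3-methoxy-2-methylbut-2-enoate
Product: 13 (E)-3-methoxy-2-methylbut-2-enoic acid
Conditions: KOH, MeOH/H2O, 60 °C; then HCl (aq), 0 °C, pH 3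
Reagents that add atoms: potassium hydroxide, [K+].[OH-]
Why: Saponification; the beta-alkoxy acrylate resists conjugate attack by hydroxide, and cold acidification to pH 3 avoids enol ether hydrolysis and decarboxylation.

Step 9
Reactants: 10 methyl (R)-3-[4-(benzyloxy)-6-methoxy-2-(trifluoromethylsulfonyloxy)-3-(trimethylsilyl)phenyl]-3-phenylpropanoate; 13 (E)-3-methoxy-2-methylbut-2-enoic acid
Product: 16 methyl (R)-3-[5-(benzyloxy)-7-methoxy-2,3-dimethyl-4-oxo-4H-chromen-8-yl]-3-phenylpropanoate, via C4a≡C8a aryne 14 (not isolated), via ortho-hydroxyaryl ketone 15 (not isolated)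
Conditions: CsF (excess), THF, 125 °C, sealed tube
Reagents that add atoms: none
Why: Fluoride attacks silicon in 10 and the aryl anion expels triflate to give aryne 14. The cesium carboxylate of 13 adds through oxygen at C8a, and the anion that develops at C4a attacks the adjacent ester carbonyl through a four-membered alkoxide that opens to the phenoxide of 15, a net insertion of the aryne into the C–O bond of the acid. The C8a phenoxide then adds to the beta-carbon of the methoxy enone and methoxide leaves (6-endo-trig oxa-Michael addition followed by E1cB elimination), closing ring B as the chromone irreversibly. The closest known reaction type is the CsF-mediated insertion of arynes into carboxylic acids to give ortho-hydroxyaryl ketones, with in situ closure of acrylic and propiolic acid adducts to chromanones and flavones. No stereocentre is formed and the benzylic centre is not acidic under these conditions. The step needs regioselective addition to an unsymmetrical aryne, secured by the C5 benzyloxy group, whose inductive pull places the negative charge at C4a and the nucleophile at the distal C8a. It also needs acyl transfer to beat protonation of the aryl anion, which hot THF, excess CsF and the absence of protic additives favour. Any lactonisation of the phenoxide onto the side-chain ester is reversed by the methoxide released, whose exchange with a methyl ester is degenerate.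

Step 10
Reactants: 16 methyl (R)-3-[5-(benzyloxy)-7-methoxy-2,3-dimethyl-4-oxo-4H-chromen-8-yl]-3-phenylpropanoate
Product: 17 methyl (R)-3-[(2S,3S,4R)-5-(benzyloxy)-4-hydroxy-7-methoxy-2,3-dimethylchroman-8-yl]-3-phenylpropanoate (all-cis; C4 configuration of no consequence)
Conditions: H2 (100 bar), Ru(cod)(2-methylallyl)2 (cat.), SINpEt·HBF4 (whichever enantiomer leads to the 2S series), KOt-Bu (cat., for catalyst formation), hexane/toluene, 40 °C
Reagents that add atoms: none
Why: Proposed new method: the chiral ruthenium–NHC hydride (NHC = 1,3-bis[1-(naphthalen-1-yl)ethyl]imidazolin-2-ylidene) should bind one face of the pyranone ring of 16 and deliver both hydrogens to C2 and C3 from that face, so the methyl groups must end up cis and the catalyst alone chooses (2S,3R) over (2R,3S), the benzylic centre being too remote to interfere; the closest known reaction type is the ruthenium–NHC-catalysed asymmetric hydrogenation of 2-substituted chromones and flavones, which also reduces the C4 carbonyl to the cis alcohol and is followed by re-oxidation, whereas a 2,3-dialkylchromone with a tetrasubstituted C2=C3 bond has not been shown.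

Step 11
Reactants: 17 methyl (R)-3-[(2S,3S,4R)-5-(benzyloxy)-4-hydroxy-7-methoxy-2,3-dimethylchroman-8-yl]-3-phenylpropanoate
Product: 18 methyl (R)-3-[(2S,3R)-5-(benzyloxy)-7-methoxy-2,3-dimethyl-4-oxochroman-8-yl]-3-phenylpropanoate
Conditions: Dess–Martin periodinane, NaHCO3, CH2Cl2, 0 °C to rt
Reagents that add atoms: none
Why: Dess–Martin oxidation of a secondary benzylic alcohol under buffered, near-neutral conditions restores the C4 ketone without touching C3 (its descriptor changes from S to R only because the CIP priorities change).

Step 12
Reactants: 18 methyl (R)-3-[(2S,3R)-5-(benzyloxy)-7-methoxy-2,3-dimethyl-4-oxochroman-8-yl]-3-phenylpropanoate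
Product: 19 methyl (R)-3-[(2S,3R)-5-hydroxy-7-methoxy-2,3-dimethyl-4-oxochroman-8-yl]-3-phenylpropanoate
Conditions: H2 (1 atm), Pd/C, EtOAc, rt
Reagents that add atoms: none
Why: Hydrogenolysis of a benzyl aryl ether; no acid or base is present, so the cis C2/C3 pair is safe, and the electron-rich, hydrogen-bonded aryl ketone should not be reduced at 1 atm.

Step 13
Reactants: 19 methyl (R)-3-[(2S,3R)-5-hydroxy-7-methoxy-2,3-dimethyl-4-oxochroman-8-yl]-3-phenylpropanoate
Product: 20 methyl (R)-3-[(2S,3R)-7-methoxy-2,3-dimethyl-5-(2-methylbut-3-en-2-yloxy)-4-oxochroman-8-yl]-3-phenylpropanoate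
Conditions: tert-butyl 2-methylbut-3-en-2-yl carbonate, Pd(PPh3)4 (cat.), THF, 0 °C
Reagents that add atoms: tert-butyl (2-methylbut-3-en-2-yl) carbonate, CC(C)(C)OC(=O)OC(C)(C)C=C
Why: Tsuji–Trost O-allylation; zerovalent palladium ionises the tertiary carbonate with loss of CO2, the tert-butoxide formed deprotonates the phenol, and the phenoxide attacks the more substituted terminus of the dimethylallyl complex under kinetic control at 0 °C; the reaction is stopped and freed from palladium before the ether can isomerise to the linear one.

Step 14
Reactants: 20 methyl (R)-3-[(2S,3R)-7-methoxy-2,3-dimethyl-5-(2-methylbut-3-en-2-yloxy)-4-oxochroman-8-yl]-3-phenylpropanoate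
Product: 21 methyl (R)-3-[(2S,3R)-5-hydroxy-7-methoxy-2,3-dimethyl-6-(3-methylbut-2-en-1-yl)-4-oxochroman-8-yl]-3-phenylpropanoate
Conditions: toluene, 110 °C
Reagents that add atoms: none
Why: Aromatic Claisen rearrangement ([3,3]-sigmatropic shift, then tautomerisation); C6 is the only free ortho position of the C5 oxygen and the allyl inversion turns the 1,1-dimethylallyl ether into the 3-methylbut-2-enyl group; C8 is blocked, so any para migration is reversible, and the medium is neutral.

Step 15
Reactants: 21 methyl (R)-3-[(2S,3R)-5-hydroxy-7-methoxy-2,3-dimethyl-6-(3-methylbut-2-en-1-yl)-4-oxochroman-8-yl]-3-phenylpropanoate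
Product: 22 (R)-3-[(2S,3R)-5-hydroxy-7-methoxy-2,3-dimethyl-6-(3-methylbut-2-en-1-yl)-4-oxochroman-8-yl]-3-phenylpropanoic acid
Conditions: Me3SnOH, 1,2-dichloroethane, 70 °C; then dilute HCl
Reagents that add atoms: trimethyltin hydroxide, C[Sn](C)(C)O
Why: Methyl ester cleavage by trimethyltin hydroxide, a near-neutral hydroxide transfer; it avoids the strong base that would epimerise C3 or open ring B and the strong acid that would cyclise the prenyl phenol.

## Compound list

1 | 5,7-dihydroxy-2H-chromen-2-one (5,7-dihydroxycoumarin) | O=C1C=Cc2c(O)cc(O)cc2O1 | starting material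
2 | 7-(benzyloxy)-5-hydroxy-2H-chromen-2-one | O=C1C=Cc2c(O)cc(OCc3ccccc3)cc2O1 | intermediate
3 | 7-(benzyloxy)-5-methoxy-2H-chromen-2-one | O=C1C=Cc2c(OC)cc(OCc3ccccc3)cc2O1 | intermediate
4 | phenylboronic acid | OB(O)c1ccccc1 | starting material
5 | (R)-7-(benzyloxy)-5-methoxy-4-phenylchroman-2-one | O=C1C[C@H](c2ccccc2)c2c(OC)cc(OCc3ccccc3)cc2O1 | intermediate
6 | (R)-7-(benzyloxy)-8-bromo-5-methoxy-4-phenylchroman-2-one | O=C1C[C@H](c2ccccc2)c2c(OC)cc(OCc3ccccc3)c(Br)c2O1 | intermediate
7 | methyl (R)-3-[4-(benzyloxy)-3-bromo-2-hydroxy-6-methoxyphenyl]-3-phenylpropanoate | COc1cc(OCc3ccccc3)c(Br)c(O)c1[C@H](CC(=O)OC)c1ccccc1 | intermediate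
8 | methyl (R)-3-[4-(benzyloxy)-3-bromo-6-methoxy-2-(trimethylsilyloxy)phenyl]-3-phenylpropanoate | COc1cc(OCc3ccccc3)c(Br)c(O[Si](C)(C)C)c1[C@H](CC(=O)OC)c1ccccc1 | intermediate
9 | lithium 3-(benzyloxy)-5-methoxy-6-[(R)-3-methoxy-3-oxo-1-phenylpropyl]-2-(trimethylsilyl)phenolate | COc1cc(OCc3ccccc3)c([Si](C)(C)C)c([O-])c1[C@H](CC(=O)OC)c1ccccc1.[Li+] | intermediate
10 | methyl (R)-3-[4-(benzyloxy)-6-methoxy-2-(trifluoromethylsulfonyloxy)-3-(trimethylsilyl)phenyl]-3-phenylpropanoate | COc1cc(OCc3ccccc3)c([Si](C)(C)C)c(OS(=O)(=O)C(F)(F)F)c1[C@H](CC(=O)OC)c1ccccc1 | intermediate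
11 | methyl 2-methyl-3-oxobutanoate | COC(=O)C(C)C(C)=O | starting material
12 | methyl (E)-3-methoxy-2-methylbut-2-enoate | CO/C(C)=C(\C)C(=O)OC | intermediate
13 | (E)-3-methoxy-2-methylbut-2-enoic acid | CO/C(C)=C(\C)C(=O)O | intermediate
14 | methyl (R)-3-[4-(benzyloxy)-6-methoxy-2,3-didehydrophenyl]-3-phenylpropanoate (the C4a≡C8a aryne) | COC1=C([C@H](CC(=O)OC)c2ccccc2)C#CC(OCc2ccccc2)=C1 | intermediate
15 | methyl (R)-3-[4-(benzyloxy)-2-hydroxy-6-methoxy-3-[(E)-3-methoxy-2-methylbut-2-enoyl]phenyl]-3-phenylpropanoate (present as its cesium phenoxide) | COc1cc(OCc3ccccc3)c(C(=O)/C(C)=C(\C)OC)c(O)c1[C@H](CC(=O)OC)c1ccccc1 | intermediate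
16 | methyl (R)-3-[5-(benzyloxy)-7-methoxy-2,3-dimethyl-4-oxo-4H-chromen-8-yl]-3-phenylpropanoate | COc1cc(OCc3ccccc3)c2c(c1[C@H](CC(=O)OC)c1ccccc1)OC(C)=C(C)C2=O | intermediate
17 | methyl (R)-3-[(2S,3S,4R)-5-(benzyloxy)-4-hydroxy-7-methoxy-2,3-dimethylchroman-8-yl]-3-phenylpropanoate (all-cis) | COc1cc(OCc3ccccc3)c2c(c1[C@H](CC(=O)OC)c1ccccc1)O[C@@H](C)[C@@H](C)[C@H]2O | intermediate
18 | methyl (R)-3-[(2S,3R)-5-(benzyloxy)-7-methoxy-2,3-dimethyl-4-oxochroman-8-yl]-3-phenylpropanoate | COc1cc(OCc3ccccc3)c2c(c1[C@H](CC(=O)OC)c1ccccc1)O[C@@H](C)[C@@H](C)C2=O | intermediate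
19 | methyl (R)-3-[(2S,3R)-5-hydroxy-7-methoxy-2,3-dimethyl-4-oxochroman-8-yl]-3-phenylpropanoate | COc1cc(O)c2c(c1[C@H](CC(=O)OC)c1ccccc1)O[C@@H](C)[C@@H](C)C2=O | intermediate
20 | methyl (R)-3-[(2S,3R)-7-methoxy-2,3-dimethyl-5-(2-methylbut-3-en-2-yloxy)-4-oxochroman-8-yl]-3-phenylpropanoate | COc1cc(OC(C)(C)C=C)c2c(c1[C@H](CC(=O)OC)c1ccccc1)O[C@@H](C)[C@@H](C)C2=O | intermediate
21 | methyl (R)-3-[(2S,3R)-5-hydroxy-7-methoxy-2,3-dimethyl-6-(3-methylbut-2-en-1-yl)-4-oxochroman-8-yl]-3-phenylpropanoate | COc1c(CC=C(C)C)c(O)c2c(c1[C@H](CC(=O)OC)c1ccccc1)O[C@@H](C)[C@@H](C)C2=O | intermediate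
22 | (R)-3-[(2S,3R)-5-hydroxy-7-methoxy-2,3-dimethyl-6-(3-methylbut-2-en-1-yl)-4-oxochroman-8-yl]-3-phenylpropanoic acid (CNP0172137.1) | COc1c(CC=C(C)C)c(O)c2c(c1[C@H](CC(=O)O)c1ccccc1)O[C@@H](C)[C@@H](C)C2=O | target

## Step count and least certain steps

Total steps: 15. Longest linear sequence: 13 (steps 1–6 and 9–15); steps 7 and 8 make the acid partner.

**Step 10 (proposed new method).**
- What may go wrong: slow hydrogen uptake at the tetrasubstituted, electron-rich C2=C3 bond; insufficient facial discrimination; epimerisation at C3 at the chromanone stage before the carbonyl is reduced.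
- Fallback (known chemistry): from 16, hydrogenation over Pd/C in ethyl acetate adds hydrogen syn to either face and cleaves the benzyl ether in the same operation. It gives 19 together with its ring diastereomer methyl (R)-3-[(2R,3S)-5-hydroxy-7-methoxy-2,3-dimethyl-4-oxochroman-8-yl]-3-phenylpropanoate F1. The two are diastereomers because the benzylic centre is fixed, and are separated by chromatography. The route is rejoined at 19 and steps 11 and 12 fall away, at the cost of the material that ends up as F1.

**Step 9 (key step).**
- What may go wrong: carboxylate attack at C4a instead of C8a because the branched C8 substituent shields C8a; protonation of the C4a anion before acyl transfer, which stops at the aryl ester; fluoride attack at sulfur with loss of the triflate without aryne formation.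
- Fallback: from 5, Friedel–Crafts propanoylation (propanoyl chloride, SnCl4, CH2Cl2, −20 °C) at the position that is brominated in step 4 gives (R)-7-(benzyloxy)-5-methoxy-4-phenyl-8-propanoylchroman-2-one F2. Methanolysis with NaOMe gives methyl (R)-3-[4-(benzyloxy)-2-hydroxy-6-methoxy-3-propanoylphenyl]-3-phenylpropanoate F3. A Kostanecki–Robinson reaction (Ac2O, NaOAc, heat) then builds the 2,3-dimethylchromone and rejoins the route at 16.

**Step 6.**
- What may go wrong: addition of butyllithium or of the aryllithium to the methyl ester, or ester enolisation, competing with the exchange and the silyl shift; relactonisation of the phenoxide before triflation.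
- Fallback: from 6, the side chain is taken to the alcohol level for the organolithium step.
  - LiBH4 in THF reduces the lactone to 3-(benzyloxy)-2-bromo-6-[(R)-3-hydroxy-1-phenylpropyl]-5-methoxyphenol F4.
  - HMDS gives the bis(trimethylsilyl) ether of this diol F5.
  - n-BuLi at −100 °C, Tf2O and aqueous work-up (which frees the primary alcohol) give 3-(benzyloxy)-6-[(R)-3-hydroxy-1-phenylpropyl]-5-methoxy-2-(trimethylsilyl)phenyl trifluoromethanesulfonate F6.
  - TEMPO/PhI(OAc)2 in MeCN/H2O gives (R)-3-[4-(benzyloxy)-6-methoxy-2-(trifluoromethylsulfonyloxy)-3-(trimethylsilyl)phenyl]-3-phenylpropanoic acid F7.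
  - TMSCHN2 in MeOH/toluene gives 10.

**Step 3.**
- What may go wrong: slow 1,4-addition because the C5 methoxy group is peri to C4 and the coumarin is electron-rich, so that protodeboronation of 4 wins.
- Fallback: from 3, oxidative Heck-type C4 arylation with 4 (Pd(OAc)2, 1,10-phenanthroline, O2, DMF) gives 7-(benzyloxy)-5-methoxy-4-phenyl-2H-chromen-2-one F8. Copper hydride asymmetric conjugate reduction (Cu(OAc)2, DTBM-SEGPHOS enantiomer chosen for the (R) product, diethoxymethylsilane, t-BuOH, toluene) returns to the route at 5.

**Step 15.**
- What may go wrong: epimerisation at C3 to the trans isomer by enolisation or by ring opening and reclosure during ester cleavage.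
- Fallback: from 21, enzymatic hydrolysis with pig liver esterase in pH 7 phosphate buffer/acetone gives 22 directly. No new compound is made.

## Further compounds

F1 | step 10 | methyl (R)-3-[(2R,3S)-5-hydroxy-7-methoxy-2,3-dimethyl-4-oxochroman-8-yl]-3-phenylpropanoate | COc1cc(O)c2c(c1[C@H](CC(=O)OC)c1ccccc1)O[C@H](C)[C@H](C)C2=O
F2 | step 9 | (R)-7-(benzyloxy)-5-methoxy-4-phenyl-8-propanoylchroman-2-one | O=C1C[C@H](c2ccccc2)c2c(OC)cc(OCc3ccccc3)c(C(=O)CC)c2O1
F3 | step 9 | methyl (R)-3-[4-(benzyloxy)-2-hydroxy-6-methoxy-3-propanoylphenyl]-3-phenylpropanoate | COc1cc(OCc3ccccc3)c(C(=O)CC)c(O)c1[C@H](CC(=O)OC)c1ccccc1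
F4 | step 6 | 3-(benzyloxy)-2-bromo-6-[(R)-3-hydroxy-1-phenylpropyl]-5-methoxyphenol | COc1cc(OCc3ccccc3)c(Br)c(O)c1[C@H](CCO)c1ccccc1
F5 | step 6 | {3-(benzyloxy)-2-bromo-5-methoxy-6-[(R)-1-phenyl-3-(trimethylsilyloxy)propyl]phenoxy}trimethylsilane | COc1cc(OCc3ccccc3)c(Br)c(O[Si](C)(C)C)c1[C@H](CCO[Si](C)(C)C)c1ccccc1
F6 | step 6 | 3-(benzyloxy)-6-[(R)-3-hydroxy-1-phenylpropyl]-5-methoxy-2-(trimethylsilyl)phenyl trifluoromethanesulfonate | COc1cc(OCc3ccccc3)c([Si](C)(C)C)c(OS(=O)(=O)C(F)(F)F)c1[C@H](CCO)c1ccccc1
F7 | step 6 | (R)-3-[4-(benzyloxy)-6-methoxy-2-(trifluoromethylsulfonyloxy)-3-(trimethylsilyl)phenyl]-3-phenylpropanoic acid | COc1cc(OCc3ccccc3)c([Si](C)(C)C)c(OS(=O)(=O)C(F)(F)F)c1[C@H](CC(=O)O)c1ccccc1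
F8 | step 3 | 7-(benzyloxy)-5-methoxy-4-phenyl-2H-chromen-2-one | O=C1C=C(c2ccccc2)c2c(OC)cc(OCc3ccccc3)cc2O1
F0 | step 15 | none | none
A1 | alternative 1 | 3-ethoxy-4-(3-methylbut-2-en-1-yl)cyclobut-2-en-1-one | O=C1C=C(OCC)C1CC=C(C)C
A2 | alternative 1 | (R)-5-(tert-butyldimethylsilyloxy)-3-phenyl-1-(triisopropylsilyloxy)pent-1-yne | CC(C)[Si](OC#C[C@H](CCO[Si](C)(C)C(C)(C)C)c1ccccc1)(C(C)C)C(C)C
A3 | alternative 1 | 2-[(R)-3-(tert-butyldimethylsilyloxy)-1-phenylpropyl]-5-ethoxy-6-(3-methylbut-2-en-1-yl)-3-(triisopropylsilyloxy)phenol | Oc1c(CC=C(C)C)c(OCC)cc(O[Si](C(C)C)(C(C)C)C(C)C)c1[C@H](CCO[Si](C)(C)C(C)(C)C)c1ccccc1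
A4 | alternative 2 | methyl (R)-3-[4-acetoxy-3-(2-diazopropanoyl)-2-ethoxy-6-methoxy-5-(3-methylbut-2-en-1-yl)phenyl]-3-phenylpropanoate | COc1c(CC=C(C)C)c(OC(C)=O)c(C(=O)C(C)=[N+]=[N-])c(OCC)c1[C@H](CC(=O)OC)c1ccccc1
A5 | alternative 2 | methyl (R)-3-[(2S,3R)-5-acetoxy-7-methoxy-2,3-dimethyl-6-(3-methylbut-2-en-1-yl)-4-oxochroman-8-yl]-3-phenylpropanoate | COc1c(CC=C(C)C)c(OC(C)=O)c2c(c1[C@H](CC(=O)OC)c1ccccc1)O[C@@H](C)[C@@H](C)C2=O
A6 | alternative 3 | methyl (R)-3-[3-iodo-6-methoxy-4-(methoxymethoxy)-2-{[(2S,3R)-4-[methoxy(methyl)amino]-3-methyl-4-oxobutan-2-yl]oxy}-5-(3-methylbut-2-en-1-yl)phenyl]-3-phenylpropanoate | COc1c(CC=C(C)C)c(OCOC)c(I)c(O[C@@H](C)[C@@H](C)C(=O)N(C)OC)c1[C@H](CC(=O)OC)c1ccccc1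
A7 | alternative 3 | methyl (R)-3-[(2S,3R)-7-methoxy-5-(methoxymethoxy)-2,3-dimethyl-6-(3-methylbut-2-en-1-yl)-4-oxochroman-8-yl]-3-phenylpropanoate | COc1c(CC=C(C)C)c(OCOC)c2c(c1[C@H](CC(=O)OC)c1ccccc1)O[C@@H](C)[C@@H](C)C2=O
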